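**Plan**
1. Retrosynthesis: the O7–Si bond is cut last. Ring C is then cut at O1–C2 and at C4–C4a, giving a ring A C,O-dianion (from a 2-bromo-5-silyloxyphenol) and an E-cinnamoyl Weinreb amide that carries the complete ring B.
2. Enabling feature: in ring A the ketone carbon C4 sits on C4a, ortho to the ether oxygen O1 on C8a and para to the C7 oxygen. A phenoxide oxygen beside an aryl anion (1,3-C,O-dinucleophile) therefore matches the acyl carbon C4 and the β-carbon C2 of the enoyl unit (1,3-dielectrophile).
3. Ring B is cut at the enamide C=C (Horner–Wadsworth–Emmons), at the aryl–alkenyl bond of the hydroxy side chain (Heck), at the prenyl C=C (cross-metathesis) and at the aryl–allyl bond (Claisen), back to 3-bromo-4-hydroxybenzaldehyde.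
4. Forward: the ring B aldehyde is built on the preformed benzene ring (steps 1–5) and extended to the Weinreb amide (step 6); the ring A partner is made in step 7; step 8 joins the halves and closes ring C; step 9 frees the C7 phenol.
5. Stereochemistry: C2 (S), the only stereocentre, is set in step 8 by a cinchona thiourea catalyst during the oxa-Michael ring closure; both E olefins come from the Heck and Horner–Wadsworth–Emmons steps.

Key step: step 8

Assumption: of the two pseudo-enantiomeric cinchona thioureas, the quinidine-derived one is taken to deliver the (2S) flavanone; if the facial sense is the reverse, the quinine-derived catalyst is used in the same way.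

**Step 1**
Reactants: 1 3-bromo-4-hydroxybenzaldehyde; 2 allyl bromide
Product: 3 4-(allyloxy)-3-bromobenzaldehyde
Conditions: K2CO3, acetone, reflux
Reagents that add atoms: none
Why: Williamson ether synthesis, in which the phenoxide formed by K2CO3 displaces bromide from the allylic halide while the aldehyde and the aryl bromide stay inert.

**Step 2**
Reactants: 3 4-(allyloxy)-3-bromobenzaldehyde
Product: 4 3-allyl-5-bromo-4-hydroxybenzaldehyde
Conditions: N,N-diethylaniline, 200 °C
Reagents that add atoms: none
Why: Aromatic Claisen rearrangement, whose [3,3]-sigmatropic shift can only reach the unsubstituted ortho carbon because the other one is blocked by bromine, after which tautomerisation restores the phenol.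

**Step 3**
Reactants: 4 3-allyl-5-bromo-4-hydroxybenzaldehyde
Product: 5 3-allyl-5-bromo-4-methoxybenzaldehyde
Conditions: MeI, K2CO3, DMF, rt
Reagents that add atoms: iodomethane, CI
Why: Williamson O-methylation, in which the small electrophile reaches the doubly ortho-substituted phenoxide and the weak base should not move the allyl double bond into conjugation.

**Step 4**
Reactants: 5 3-allyl-5-bromo-4-methoxybenzaldehyde; 6 2-methylbut-2-ene
Product: 7 3-bromo-4-methoxy-5-(3-methylbut-2-en-1-yl)benzaldehyde
Conditions: second-generation Grubbs catalyst RuCl2(=CHPh)(PCy3)(H2IMes) (3 mol %), 2-methylbut-2-ene/CH2Cl2, 40 °C, sealed vessel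
Reagents that add atoms: none
Why: Olefin cross-metathesis, in which the terminal allyl olefin exchanges its methylene for the isopropylidene unit of the excess 2-methylbut-2-ene with loss of propene, and the trisubstituted product is too hindered to react further.

**Step 5**
Reactants: 7 3-bromo-4-methoxy-5-(3-methylbut-2-en-1-yl)benzaldehyde; 8 2-methylbut-3-en-2-ol
Product: 9 3-[(E)-3-hydroxy-3-methylbut-1-en-1-yl]-4-methoxy-5-(3-methylbut-2-en-1-yl)benzaldehyde
Conditions: Pd(OAc)2 (5 mol %), P(o-tol)3 (10 mol %), NaOAc, DMF, 110 °C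
Reagents that add atoms: none
Why: Mizoroki–Heck reaction, in which the arylpalladium bromide inserts the monosubstituted olefin at its terminal carbon and syn β-hydride elimination gives the E-styrene, while the trisubstituted prenyl olefin is too hindered to insert and the tertiary carbinol cannot isomerise to a carbonyl compound.

**Step 6**
Reactants: 9 3-[(E)-3-hydroxy-3-methylbut-1-en-1-yl]-4-methoxy-5-(3-methylbut-2-en-1-yl)benzaldehyde; 10 diethyl {2-[methoxy(methyl)amino]-2-oxoethyl}phosphonate
Product: 11 (E)-3-{3-[(E)-3-hydroxy-3-methylbut-1-en-1-yl]-4-methoxy-5-(3-methylbut-2-en-1-yl)phenyl}-N-methoxy-N-methylprop-2-enamide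
Conditions: LiCl, DBU, MeCN, rt
Reagents that add atoms: none
Why: Horner–Wadsworth–Emmons olefination under Masamune–Roush conditions, in which the lithium-chelated phosphonate is deprotonated by the amidine base and should give the E-enamide, and the mild base leaves the tertiary alcohol untouched.

**Step 7**
Reactants: 12 4-bromobenzene-1,3-diol
Product: 13 2-bromo-5-[(tert-butyldimethylsilyl)oxy]phenol
Conditions: TBSCl (1.0 equiv), imidazole, CH2Cl2, −20 to 0 °C
Reagents that add atoms: tert-butyldimethylsilyl chloride, CC(C)(C)[Si](C)(C)Cl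
Why: Imidazole-promoted silyl ether formation, in which the hydroxyl para to bromine is the less hindered one and should be silylated first, leaving the hydroxyl flanked by bromine free for the later ring closure.

**Step 8**
Reactants: 13 2-bromo-5-[(tert-butyldimethylsilyl)oxy]phenol; 11 (E)-3-{3-[(E)-3-hydroxy-3-methylbut-1-en-1-yl]-4-methoxy-5-(3-methylbut-2-en-1-yl)phenyl}-N-methoxy-N-methylprop-2-enamide
Product: 17 (2S)-7-[(tert-butyldimethylsilyl)oxy]-2-{3-[(E)-3-hydroxy-3-methylbut-1-en-1-yl]-4-methoxy-5-(3-methylbut-2-en-1-yl)phenyl}chroman-4-one, via aryllithium 14 (not isolated), via tetrahedral adduct 15 (not isolated), via chalcone 16 (not isolated)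
Conditions: one telescoped operation: i) 13, n-BuLi then t-BuLi, THF, −78 °C; ii) 11 (as its lithium alkoxide, from LiN(SiMe3)2), −78 to −20 °C; iii) AcOH, −78 °C, pH 7 wash, change of solvent to toluene; iv) 1-[3,5-bis(trifluoromethyl)phenyl]-3-[(8R,9R)-6'-methoxycinchonan-9-yl]thiourea (from 9-amino-9-deoxy-epi-quinidine, 10 mol %), toluene, 0 °C to rt
Reagents that add atoms: none
Why: Bromine–lithium exchange on the lithium phenoxide of 13 gives the C,O-dianion 14, whose aryl carbon (the future C4a) adds 1,2 to the Weinreb amide to form the C4–C4a bond, and the N,O-chelated adduct 15 survives until the acetic acid quench releases the 2'-hydroxychalcone 16. The thiourea then binds the enone carbonyl through its two N–H bonds while its quinuclidine nitrogen takes the proton of the 2'-hydroxyl, and the phenol oxygen (O1) adds to the β-carbon (C2) in a 6-endo-trig oxa-Michael closure of ring C. The closest known reaction types are the acylation of aryllithiums by Weinreb amides and the cinchona-thiourea-catalysed asymmetric cyclisation of 2'-hydroxychalcones to flavanones. The C2 stereocentre is set by the catalyst, which should expose one face of the E-enone to O1 (S under the assumption above). The step needs 1,2- over 1,4-addition and C- over O-acylation, which the hard aryllithium, the chelating Weinreb group and the much lower nucleophilicity of the phenoxide oxygen should secure. It also needs the catalysed ring closure to outrun the uncatalysed one, which the neutral non-polar medium and the silyl ether at C7 (it keeps the second phenol from ionising) should secure.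

**Step 9**
Reactants: 17 (2S)-7-[(tert-butyldimethylsilyl)oxy]-2-{3-[(E)-3-hydroxy-3-methylbut-1-en-1-yl]-4-methoxy-5-(3-methylbut-2-en-1-yl)phenyl}chroman-4-one
Product: 18 (2S)-7-hydroxy-2-{3-[(E)-3-hydroxy-3-methylbut-1-en-1-yl]-4-methoxy-5-(3-methylbut-2-en-1-yl)phenyl}chroman-4-one
Conditions: TBAF, AcOH (1:1), THF, 0 °C
Reagents that add atoms: none
Why: Fluoride-induced desilylation of the aryl silyl ether, with the acetic acid buffer keeping the medium from becoming basic so that the flavanone should not open by retro-oxa-Michael reaction and C2 keeps its configuration.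

**Compound list**
1 | 3-bromo-4-hydroxybenzaldehyde | O=Cc1ccc(O)c(Br)c1 | starting material
2 | allyl bromide (3-bromoprop-1-ene) | C=CCBr | starting material
3 | 4-(allyloxy)-3-bromobenzaldehyde | O=Cc1ccc(OCC=C)c(Br)c1 | intermediate
4 | 3-allyl-5-bromo-4-hydroxybenzaldehyde | O=Cc1cc(Br)c(O)c(CC=C)c1 | intermediate
5 | 3-allyl-5-bromo-4-methoxybenzaldehyde | COc1c(Br)cc(C=O)cc1CC=C | intermediate
6 | 2-methylbut-2-ene | CC=C(C)C | starting material
7 | 3-bromo-4-methoxy-5-(3-methylbut-2-en-1-yl)benzaldehyde | COc1c(Br)cc(C=O)cc1CC=C(C)C | intermediate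
8 | 2-methylbut-3-en-2-ol | C=CC(C)(C)O | starting material
9 | 3-[(E)-3-hydroxy-3-methylbut-1-en-1-yl]-4-methoxy-5-(3-methylbut-2-en-1-yl)benzaldehyde | COc1c(/C=C/C(C)(C)O)cc(C=O)cc1CC=C(C)C | intermediate
10 | diethyl {2-[methoxy(methyl)amino]-2-oxoethyl}phosphonate | CCOP(=O)(CC(=O)N(C)OC)OCC | starting material
11 | (E)-3-{3-[(E)-3-hydroxy-3-methylbut-1-en-1-yl]-4-methoxy-5-(3-methylbut-2-en-1-yl)phenyl}-N-methoxy-N-methylprop-2-enamide | COc1c(/C=C/C(C)(C)O)cc(/C=C/C(=O)N(C)OC)cc1CC=C(C)C | intermediate
12 | 4-bromobenzene-1,3-diol (4-bromoresorcinol) | Oc1ccc(Br)c(O)c1 | starting material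
13 | 2-bromo-5-[(tert-butyldimethylsilyl)oxy]phenol | CC(C)(C)[Si](C)(C)Oc1ccc(Br)c(O)c1 | intermediate
14 | lithium 5-[(tert-butyldimethylsilyl)oxy]-2-lithiophenolate | [Li]Oc1cc(O[Si](C)(C)C(C)(C)C)ccc1[Li] | intermediate
15 | trilithium salt of the tetrahedral adduct of 14 with 11 (C4 bears O–Li, N(OMe)Me, the styryl group and the ring A aryl group; configuration at this carbon not defined) | COc1c(/C=C/C(C)(C)O[Li])cc(/C=C/C(O[Li])(N(C)OC)c2ccc(O[Si](C)(C)C(C)(C)C)cc2O[Li])cc1CC=C(C)C | intermediate
16 | (E)-1-{4-[(tert-butyldimethylsilyl)oxy]-2-hydroxyphenyl}-3-{3-[(E)-3-hydroxy-3-methylbut-1-en-1-yl]-4-methoxy-5-(3-methylbut-2-en-1-yl)phenyl}prop-2-en-1-one | COc1c(/C=C/C(C)(C)O)cc(/C=C/C(=O)c2ccc(O[Si](C)(C)C(C)(C)C)cc2O)cc1CC=C(C)C | intermediate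
17 | (2S)-7-[(tert-butyldimethylsilyl)oxy]-2-{3-[(E)-3-hydroxy-3-methylbut-1-en-1-yl]-4-methoxy-5-(3-methylbut-2-en-1-yl)phenyl}chroman-4-one | COc1c(/C=C/C(C)(C)O)cc([C@@H]2CC(=O)c3ccc(O[Si](C)(C)C(C)(C)C)cc3O2)cc1CC=C(C)C | intermediate
18 | (2S)-7-hydroxy-2-{3-[(E)-3-hydroxy-3-methylbut-1-en-1-yl]-4-methoxy-5-(3-methylbut-2-en-1-yl)phenyl}chroman-4-one (CNP0222710.1) | COc1c(/C=C/C(C)(C)O)cc([C@@H]2CC(=O)c3ccc(O)cc3O2)cc1CC=C(C)C | target

**Totals**
Total step count: 9. Longest linear sequence: 8 steps (steps 1–6, 8 and 9); step 7 is a one-step side branch.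

**Steps most likely to fail**

Step 8. The aryllithium may add in conjugate fashion, the ring closure may proceed with poor facial selectivity, and because the oxa-Michael addition is reversible the enantiomeric purity may erode as the mixture approaches equilibrium. The fallback sets out from chalcone 16 and replaces asymmetric catalysis by resolution. Ring closure without chiral control (NaOAc, EtOH, reflux) should give the racemic silyl flavanone F1. Asymmetric transfer hydrogenation with RuCl(p-cymene)[(R,R)-TsDPEN] and HCO2Na in water/ethyl acetate at rt should then reduce the (2R) enantiomer to the cis-(2R,4R)-flavan-4-ol F2 and leave the (2S) ketone, which is separated and comes back to the route at 17. The same treatment can also be used to raise the enantiomeric purity of 17 obtained from step 8.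

Step 9. Basic fluoride may open the flavanone by retro-oxa-Michael reaction and scramble C2, and too acidic a buffer may ionise the tertiary allylic alcohol. The fallback sets out from chalcone 16 and moves the fluoride treatment ahead of the stereocentre. Buffered TBAF/AcOH should give the 2',4'-dihydroxychalcone F3. Acetic anhydride (1 equiv) with pyridine at 0 °C should acetylate only the non-chelated 4'-hydroxyl to give the 4'-acetoxy-2'-hydroxychalcone F4. The thiourea-catalysed ring closure of step 8 should then give the (2S)-7-acetoxyflavanone F5. Neutral enzymatic deacetylation (Candida antarctica lipase B, n-butanol, tert-butyl methyl ether, rt) comes back to the route at 18.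

Step 5. The prenyl double bond may migrate into conjugation through reversible Pd–H addition and elimination at 110 °C, and oxidative addition at the bromide beside the methoxy group may be slow. The fallback sets out from 7 and forms the same bond by transmetalation instead of olefin insertion. Suzuki–Miyaura coupling of 7 with commercial (E)-2-methyl-4-(4,4,5,5-tetramethyl-1,3,2-dioxaborolan-2-yl)but-3-en-2-ol (Pd(dppf)Cl2, K3PO4, dioxane/water, 80 °C) should give the E-styrene directly and comes back to the route at 9.

**Further compounds**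
F1 | step 8 | racemic 7-[(tert-butyldimethylsilyl)oxy]-2-{3-[(E)-3-hydroxy-3-methylbut-1-en-1-yl]-4-methoxy-5-(3-methylbut-2-en-1-yl)phenyl}chroman-4-one | COc1c(/C=C/C(C)(C)O)cc(C2CC(=O)c3ccc(O[Si](C)(C)C(C)(C)C)cc3O2)cc1CC=C(C)C
F2 | step 8 | (2R,4R)-7-[(tert-butyldimethylsilyl)oxy]-2-{3-[(E)-3-hydroxy-3-methylbut-1-en-1-yl]-4-methoxy-5-(3-methylbut-2-en-1-yl)phenyl}chroman-4-ol | COc1c(/C=C/C(C)(C)O)cc([C@H]2C[C@@H](O)c3ccc(O[Si](C)(C)C(C)(C)C)cc3O2)cc1CC=C(C)C
F3 | step 9 | (E)-1-(2,4-dihydroxyphenyl)-3-{3-[(E)-3-hydroxy-3-methylbut-1-en-1-yl]-4-methoxy-5-(3-methylbut-2-en-1-yl)phenyl}prop-2-en-1-one | COc1c(/C=C/C(C)(C)O)cc(/C=C/C(=O)c2ccc(O)cc2O)cc1CC=C(C)C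
F4 | step 9 | 3-hydroxy-4-[(E)-3-{3-[(E)-3-hydroxy-3-methylbut-1-en-1-yl]-4-methoxy-5-(3-methylbut-2-en-1-yl)phenyl}prop-2-enoyl]phenyl acetate | COc1c(/C=C/C(C)(C)O)cc(/C=C/C(=O)c2ccc(OC(C)=O)cc2O)cc1CC=C(C)C
F5 | step 9 | (2S)-2-{3-[(E)-3-hydroxy-3-methylbut-1-en-1-yl]-4-methoxy-5-(3-methylbut-2-en-1-yl)phenyl}-4-oxochroman-7-yl acetate | COc1c(/C=C/C(C)(C)O)cc([C@@H]2CC(=O)c3ccc(OC(C)=O)cc3O2)cc1CC=C(C)C
F0 | step 5 | none | none
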